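**Plan**
Retrosynthesis: remove the C17 methylene and the silyl groups, cut C6–C7 of the 14-membered ring, then C1–C14, then (east) C1–C2 and the C3/C4 epoxide, (west) C12–C20 and C11–C12.
Enabling feature: C6–C7 is the central σ-bond of the ring's 1,5-diene C4=C5–C6–C7–C8=C9. C6 is allylic to C4=C5 and can carry a sulfonyl-stabilised carbanion; C7 is allylic to C8=C9 and is an SN2-active chloride. The trans-fused lactone ring (O–C2–C1–C15–C16) is already in place and restricts the chain.
Forward: a west iodo triol (7 steps) and an east butenolide allyl sulfone (5 steps) are joined at C1–C14 by radical conjugate addition; the carbocycle is then closed at C6–C7; desulfonylation, α-methylenation and desilylation follow.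
Stereochemistry: C13 from methyl (S)-glycerate acetonide; C12 by chelate-controlled addition to the C12 ketone; C3 by Sharpless epoxidation; C2 by Felkin–Anh addition to the epoxy aldehyde; C1 by addition anti to the C2 substituent of the butenolide.
Olefins: E-C8=C9 from SeO2 oxidation of the E methyl of a prenyl terminus; E-C4=C5, the C6 sulfone and free O3 all from one zerovalent-palladium opening of a C3/C4 vinyl epoxide by sulfinate.

Key step: step 15

Remark: cembrane numbering is used (C1 = ring CH bearing lactone α-carbon C15; C2 = lactone O–CH; C3 = CH–O; C4(methyl C18)=C5; C6; C7; C8(methyl C19)=C9; C10; C11; C12 bearing C20H2–O; C13; C14; C16 = lactone C=O; C17 = exocyclic CH2); the target is (1R,2R,3S,12S,13S,4E,8E).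

Step 1
Reactants: 1 methyl (4S)-2,2-dimethyl-1,3-dioxolane-4-carboxylate
Product: 2 (4S)-N-methoxy-N,2,2-trimethyl-1,3-dioxolane-4-carboxamide
Conditions: MeNH(OMe)·HCl, i-PrMgCl, THF, −20 °C
Reagents that add atoms: N,O-dimethylhydroxylamine hydrochloride, CNOC.Cl
Why: Weinreb amide formation by aminolysis of the ester with the chloromagnesium amide, cold enough that the α-alkoxy stereocenter (C13) should not epimerise.

Step 2
Reactants: 2 (4S)-N-methoxy-N,2,2-trimethyl-1,3-dioxolane-4-carboxamide; 3 5-bromo-2-methylpent-2-ene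
Product: 5 1-[(4S)-2,2-dimethyl-1,3-dioxolan-4-yl]-5-methylhex-4-en-1-one, via (4-methylpent-3-en-1-yl)magnesium bromide 4 (not isolated)
Conditions: 3, Mg, THF, rt; then 2, THF, 0 °C; aq. NH4Cl
Reagents that add atoms: none
Why: Grignard addition to a Weinreb amide should stop at the ketone because the chelated tetrahedral intermediate survives until work-up.

Step 3
Reactants: 5 1-[(4S)-2,2-dimethyl-1,3-dioxolan-4-yl]-5-methylhex-4-en-1-one; 6 (chloromethyl)dimethyl(propan-2-yloxy)silane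
Product: 9 (2S)-2-[(4S)-2,2-dimethyl-1,3-dioxolan-4-yl]-6-methylhept-5-ene-1,2-diol, via {[dimethyl(propan-2-yloxy)silyl]methyl}magnesium chloride 7 (not isolated), via β-hydroxy silane 8 (not isolated)
Conditions: 6, Mg, THF, rt; then 5, Et2O/THF, −78 °C; aq. NH4Cl; then KF, KHCO3, 30% H2O2, THF/MeOH, rt
Reagents that add atoms: hydrogen peroxide, OO
Why: Cram-chelate Grignard addition (Mg bridging the ketone oxygen and the dioxolane oxygen on C13) should deliver the silylmethyl group to the face of C13–H and set C12 as in the target (12S), and Tamao–Fleming oxidation then converts C–Si into C–OH.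

Step 4
Reactants: 9 (2S)-2-[(4S)-2,2-dimethyl-1,3-dioxolan-4-yl]-6-methylhept-5-ene-1,2-diol
Product: 10 (2S,5E)-2-[(4S)-2,2-dimethyl-1,3-dioxolan-4-yl]-6-methylhept-5-ene-1,2,7-triol
Conditions: SeO2 (cat.), t-BuOOH, salicylic acid (cat.), CH2Cl2, 0 °C to rt
Reagents that add atoms: tert-butyl hydroperoxide, CC(C)(C)OO
Why: SeO2 allylic oxidation (ene reaction then [2,3] shift) should hydroxylate only the methyl group trans to the chain, which fixes the E geometry of C8=C9.

Step 5
Reactants: 10 (2S,5E)-2-[(4S)-2,2-dimethyl-1,3-dioxolan-4-yl]-6-methylhept-5-ene-1,2,7-triol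
Product: 11 (2S,5E)-7-chloro-2-[(4S)-2,2-dimethyl-1,3-dioxolan-4-yl]-6-methylhept-5-ene-1,2-diol
Conditions: N-chlorosuccinimide, Me2S, CH2Cl2, −20 to 0 °C
Reagents that add atoms: N-chlorosuccinimide, O=C1CCC(=O)N1Cl
Why: Corey–Kim chlorination should convert only the allylic alcohol into the chloride by SN2 displacement of its alkoxysulfonium salt, without allylic transposition and without touching the saturated primary and tertiary hydroxyls.

Step 6
Reactants: 11 (2S,5E)-7-chloro-2-[(4S)-2,2-dimethyl-1,3-dioxolan-4-yl]-6-methylhept-5-ene-1,2-diol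
Product: 12 (2S,3S)-2-[(3E)-5-chloro-4-methylpent-3-en-1-yl]butane-1,2,3,4-tetrol
Conditions: AcOH/H2O (4:1), rt
Reagents that add atoms: none
Why: mild acid hydrolysis of the terminal isopropylidene acetal, under which the primary allylic chloride should survive.

Step 7
Reactants: 12 (2S,3S)-2-[(3E)-5-chloro-4-methylpent-3-en-1-yl]butane-1,2,3,4-tetrol
Product: 13 (2S,3R)-2-[(3E)-5-chloro-4-methylpent-3-en-1-yl]-4-iodobutane-1,2,3-triol
Conditions: I2, PPh3, imidazole, THF, 0 °C
Reagents that add atoms: iodine, [I][I]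
Why: Appel-type iodination should replace only the unhindered primary C14–OH, because the other primary hydroxyl (C20) is neopentyl-like next to the quaternary C12 and reacts far more slowly.

Step 8
Reactants: 14 (2E)-3-methylpent-2-en-4-yn-1-ol
Product: 15 [(2R,3R)-3-ethynyl-3-methyloxiran-2-yl]methanol
Conditions: Ti(Oi-Pr)4 (cat.), D-(−)-diisopropyl tartrate (cat.), t-BuOOH, 4 Å molecular sieves, CH2Cl2, −20 °C
Reagents that add atoms: tert-butyl hydroperoxide, CC(C)(C)OO
Why: Sharpless asymmetric epoxidation of the allylic alcohol, in which the D-(−)-tartrate should direct oxygen to the face that gives the (2R,3R)-epoxide and hence the C3 configuration of the target.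

Step 9
Reactants: 15 [(2R,3R)-3-ethynyl-3-methyloxiran-2-yl]methanol
Product: 16 (2S,3R)-3-ethynyl-3-methyloxirane-2-carbaldehyde
Conditions: PhI(OAc)2, TEMPO (cat.), CH2Cl2, rt; used directly
Reagents that add atoms: none
Why: TEMPO/PhI(OAc)2 oxidation of the primary alcohol to the aldehyde under near-neutral conditions that should leave the epoxide, the alkyne and the α-stereocenter intact.

Step 10
Reactants: 16 (2S,3R)-3-ethynyl-3-methyloxirane-2-carbaldehyde; 17 ethyl prop-2-ynoate
Product: 19 ethyl (4R)-4-[(2R,3R)-3-ethynyl-3-methyloxiran-2-yl]-4-hydroxybut-2-ynoate, via ethyl 3-lithioprop-2-ynoate 18 (not isolated)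
Conditions: 17, LiN(SiMe3)2, THF, −78 °C; then 16, −78 °C; aq. NH4Cl
Reagents that add atoms: none
Why: acetylide addition to the α,β-epoxy aldehyde under Felkin–Anh control (epoxide C–O anti to the incoming nucleophile) should give mainly the 4R alcohol, that is C2 with its oxygen anti to O3 as in the target.

Step 11
Reactants: 19 ethyl (4R)-4-[(2R,3R)-3-ethynyl-3-methyloxiran-2-yl]-4-hydroxybut-2-ynoate
Product: 21 (5R)-5-[(2R,3R)-3-ethenyl-3-methyloxiran-2-yl]furan-2(5H)-one, via (Z)-hydroxy enoate 20 (not isolated)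
Conditions: H2 (1 atm), Pd/CaCO3 poisoned with Pb(OAc)2, quinoline, EtOAc, rt; then silica gel, CH2Cl2
Reagents that add atoms: none
Why: semi-hydrogenation over poisoned palladium should reduce the ynoate to the Z enoate, which lactonises to the butenolide, and the terminal alkyne to the vinyl group, with no change at any stereocenter.

Step 12
Reactants: 21 (5R)-5-[(2R,3R)-3-ethenyl-3-methyloxiran-2-yl]furan-2(5H)-one
Product: 22 (5R)-5-[(1S,2E)-1-hydroxy-2-methyl-4-(phenylsulfonyl)but-2-en-1-yl]furan-2(5H)-one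
Conditions: PhSO2Na, AcOH, Pd(PPh3)4 (cat.), THF, rt
Reagents that add atoms: sodium benzenesulfinate, [Na+].[O-]S(=O)c1ccccc1
Why: Tsuji–Trost opening of the vinyl epoxide, in which sulfinate attacks the π-allylpalladium complex reversibly at the unhindered C6 terminus so that the E 1,4-adduct should accumulate, while the C3–O bond is never broken and C3 keeps its configuration.

Step 13
Reactants: 13 (2S,3R)-2-[(3E)-5-chloro-4-methylpent-3-en-1-yl]-4-iodobutane-1,2,3-triol; 22 (5R)-5-[(1S,2E)-1-hydroxy-2-methyl-4-(phenylsulfonyl)but-2-en-1-yl]furan-2(5H)-one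
Product: 23 (4R,5R)-4-[(2S,3S,6E)-8-chloro-2,3-dihydroxy-3-(hydroxymethyl)-7-methyloct-6-en-1-yl]-5-[(1S,2E)-1-hydroxy-2-methyl-4-(phenylsulfonyl)but-2-en-1-yl]oxolan-2-one
Conditions: (Me3Si)3SiH, AIBN (cat.), PhMe, 80 °C; 22 in excess (2 equiv, 0.5 M)
Reagents that add atoms: none
Why: Giese radical conjugate addition (iodine abstraction by the silyl radical, addition of the primary C14 radical to the butenolide β-carbon, hydrogen transfer), in which attack anti to the C2 side chain should set C1 as R and give the trans lactone.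

Step 14
Reactants: 23 (4R,5R)-4-[(2S,3S,6E)-8-chloro-2,3-dihydroxy-3-(hydroxymethyl)-7-methyloct-6-en-1-yl]-5-[(1S,2E)-1-hydroxy-2-methyl-4-(phenylsulfonyl)but-2-en-1-yl]oxolan-2-one
Product: 24 (4R,5R)-4-[(2S,3S,6E)-8-chloro-7-methyl-2,3-bis(triethylsilyloxy)-3-[(triethylsilyloxy)methyl]oct-6-en-1-yl]-5-[(1S,2E)-2-methyl-4-(phenylsulfonyl)-1-(triethylsilyloxy)but-2-en-1-yl]oxolan-2-one
Conditions: Et3SiOTf, 2,6-lutidine, CH2Cl2, −78 to 0 °C
Reagents that add atoms: triethylsilyl trifluoromethanesulfonate, CC[Si](CC)(CC)OS(=O)(=O)C(F)(F)F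
Why: silyl triflate silylation should mask all four hydroxyls (the tertiary C12–OH included), so that the sulfone α-CH2 is the only strongly acidic site left.

Step 15
Reactants: 24 (4R,5R)-4-[(2S,3S,6E)-8-chloro-7-methyl-2,3-bis(triethylsilyloxy)-3-[(triethylsilyloxy)methyl]oct-6-en-1-yl]-5-[(1S,2E)-2-methyl-4-(phenylsulfonyl)-1-(triethylsilyloxy)but-2-en-1-yl]oxolan-2-one
Product: 25 (1R,2R,3S,12S,13S,4E,8E)-6-(phenylsulfonyl)-3,12,13,20-tetrakis(triethylsilyloxy)cembra-4,8-dien-16,2-olide (C6 epimers)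
Conditions: KN(SiMe3)2 (1.2 equiv), THF, −78 to −20 °C, slow addition of 24 to 0.002 M
Reagents that add atoms: none
Why: KN(SiMe3)2 deprotonates C6 of the allyl sulfone (much more acidic than the lactone α-CH2) and the sulfonyl-stabilised allyl anion displaces chloride from the primary allylic C7 in an intramolecular SN2 alkylation. The closest known reaction type is the Julia-type alkylation of allylic sulfone carbanions by allylic halides, used at high dilution to close 14-membered carbocycles. The 14-membered ring closes in the 14-exo-tet mode at the C6–C7 bond between the two trisubstituted olefins. No stereocenter of the target is formed; C6 becomes a sulfonyl-bearing stereocenter of no consequence (epimer mixture) that is erased in step 16. The step needs α-attack of the ambident anion (C4 is fully substituted), SN2 and not SN2′ displacement (C7 is primary, C9 is hindered), retention of both E olefins (a direct displacement at low temperature touches neither) and cyclisation instead of oligomerisation (slow addition at high dilution; the trans-fused lactone and the two E olefins limit the freedom of the chain).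

Step 16
Reactants: 25 (1R,2R,3S,12S,13S,4E,8E)-6-(phenylsulfonyl)-3,12,13,20-tetrakis(triethylsilyloxy)cembra-4,8-dien-16,2-olide (C6 epimers)
Product: 26 (1R,2R,3S,12S,13S,4E,8E)-3,12,13,20-tetrakis(triethylsilyloxy)cembra-4,8-dien-16,2-olide
Conditions: Pd(PPh3)4 (cat.), NaBH4, THF/i-PrOH, 0 °C to rt
Reagents that add atoms: none
Why: palladium-catalysed hydride substitution of the allylic sulfone (ionisation to the π-allyl complex, hydride delivery to the less substituted C6 terminus and not to the fully substituted C4) should keep the E-C4=C5 olefin in place, and NaBH4 in the cold should leave the lactone.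

Step 17
Reactants: 26 (1R,2R,3S,12S,13S,4E,8E)-3,12,13,20-tetrakis(triethylsilyloxy)cembra-4,8-dien-16,2-olide
Product: 27 (1R,2R,3S,12S,13S,4E,8E)-17-(dimethylamino)-3,12,13,20-tetrakis(triethylsilyloxy)cembra-4,8-dien-16,2-olide (C15 epimers)
Conditions: LiN(i-Pr)2, THF, −78 °C; then Me2N=CH2+ I−, −78 to 0 °C
Reagents that add atoms: N,N-dimethylmethylideneammonium iodide, C[N+](C)=C.[I-]
Why: Mannich reaction of the lactone lithium enolate with the iminium salt, possible only at C15 because it is the only carbon α to the carbonyl.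

Step 18
Reactants: 27 (1R,2R,3S,12S,13S,4E,8E)-17-(dimethylamino)-3,12,13,20-tetrakis(triethylsilyloxy)cembra-4,8-dien-16,2-olide (C15 epimers)
Product: 29 (1R,2R,3S,12S,13S,4E,8E)-3,12,13,20-tetrakis(triethylsilyloxy)cembra-4,8,15(17)-trien-16,2-olide, via trimethylammonium iodide 28 (not isolated)
Conditions: MeI, THF/MeOH, rt; then sat. aq. NaHCO3, rt
Reagents that add atoms: none
Why: quaternisation followed by Hofmann-type E1cB loss of trimethylamine should give the exocyclic C15=C17 methylene and remove the C15 stereocenter.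

Step 19
Reactants: 29 (1R,2R,3S,12S,13S,4E,8E)-3,12,13,20-tetrakis(triethylsilyloxy)cembra-4,8,15(17)-trien-16,2-olide
Product: 30 (1R,2R,3S,12S,13S,4E,8E)-3,12,13,20-tetrahydroxycembra-4,8,15(17)-trien-16,2-olide
Conditions: HF·pyridine, pyridine, THF, 0 °C to rt
Reagents that add atoms: none
Why: buffered fluoride cleavage of the four triethylsilyl ethers, which the α-methylene lactone, the allylic alcohol and the olefins should tolerate.

**Compound list**
1 | methyl (4S)-2,2-dimethyl-1,3-dioxolane-4-carboxylate | COC(=O)[C@@H]1COC(C)(C)O1 | starting material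
2 | (4S)-N-methoxy-N,2,2-trimethyl-1,3-dioxolane-4-carboxamide | CON(C)C(=O)[C@@H]1COC(C)(C)O1 | intermediate
3 | 5-bromo-2-methylpent-2-ene | CC(C)=CCCBr | starting material
4 | (4-methylpent-3-en-1-yl)magnesium bromide | CC(C)=CCC[Mg]Br | intermediate
5 | 1-[(4S)-2,2-dimethyl-1,3-dioxolan-4-yl]-5-methylhex-4-en-1-one | CC(C)=CCCC(=O)[C@@H]1COC(C)(C)O1 | intermediate
6 | (chloromethyl)dimethyl(propan-2-yloxy)silane | CC(C)O[Si](C)(C)CCl | starting material
7 | {[dimethyl(propan-2-yloxy)silyl]methyl}magnesium chloride | CC(C)O[Si](C)(C)C[Mg]Cl | intermediate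
8 | (2R)-2-[(4S)-2,2-dimethyl-1,3-dioxolan-4-yl]-1-[dimethyl(propan-2-yloxy)silyl]-6-methylhept-5-en-2-ol | CC(C)O[Si](C)(C)C[C@@](O)(CCC=C(C)C)[C@@H]1COC(C)(C)O1 | intermediate
9 | (2S)-2-[(4S)-2,2-dimethyl-1,3-dioxolan-4-yl]-6-methylhept-5-ene-1,2-diol | OC[C@@](O)(CCC=C(C)C)[C@@H]1COC(C)(C)O1 | intermediate
10 | (2S,5E)-2-[(4S)-2,2-dimethyl-1,3-dioxolan-4-yl]-6-methylhept-5-ene-1,2,7-triol | OC[C@@](O)(CC/C=C(\C)CO)[C@@H]1COC(C)(C)O1 | intermediate
11 | (2S,5E)-7-chloro-2-[(4S)-2,2-dimethyl-1,3-dioxolan-4-yl]-6-methylhept-5-ene-1,2-diol | OC[C@@](O)(CC/C=C(\C)CCl)[C@@H]1COC(C)(C)O1 | intermediate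
12 | (2S,3S)-2-[(3E)-5-chloro-4-methylpent-3-en-1-yl]butane-1,2,3,4-tetrol | OC[C@@](O)(CC/C=C(\C)CCl)[C@@H](O)CO | intermediate
13 | (2S,3R)-2-[(3E)-5-chloro-4-methylpent-3-en-1-yl]-4-iodobutane-1,2,3-triol | OC[C@@](O)(CC/C=C(\C)CCl)[C@@H](O)CI | intermediate
14 | (2E)-3-methylpent-2-en-4-yn-1-ol | C#C/C(C)=C/CO | starting material
15 | [(2R,3R)-3-ethynyl-3-methyloxiran-2-yl]methanol | OC[C@H]1O[C@]1(C)C#C | intermediate
16 | (2S,3R)-3-ethynyl-3-methyloxirane-2-carbaldehyde | O=C[C@H]1O[C@]1(C)C#C | intermediate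
17 | ethyl prop-2-ynoate | C#CC(=O)OCC | starting material
18 | ethyl 3-lithioprop-2-ynoate | [Li]C#CC(=O)OCC | intermediate
19 | ethyl (4R)-4-[(2R,3R)-3-ethynyl-3-methyloxiran-2-yl]-4-hydroxybut-2-ynoate | CCOC(=O)C#C[C@@H](O)[C@H]1O[C@]1(C)C#C | intermediate
20 | ethyl (2Z,4R)-4-[(2R,3R)-3-ethenyl-3-methyloxiran-2-yl]-4-hydroxybut-2-enoate | CCOC(=O)/C=C\[C@@H](O)[C@H]1O[C@]1(C)C=C | intermediate
21 | (5R)-5-[(2R,3R)-3-ethenyl-3-methyloxiran-2-yl]furan-2(5H)-one | O=C1C=C[C@@H](O1)[C@H]2O[C@]2(C)C=C | intermediate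
22 | (5R)-5-[(1S,2E)-1-hydroxy-2-methyl-4-(phenylsulfonyl)but-2-en-1-yl]furan-2(5H)-one | O=C1C=C[C@@H](O1)[C@@H](O)/C(C)=C/CS(=O)(=O)c2ccccc2 | intermediate
23 | (4R,5R)-4-[(2S,3S,6E)-8-chloro-2,3-dihydroxy-3-(hydroxymethyl)-7-methyloct-6-en-1-yl]-5-[(1S,2E)-1-hydroxy-2-methyl-4-(phenylsulfonyl)but-2-en-1-yl]oxolan-2-one | O=C1C[C@@H](C[C@H](O)[C@@](O)(CO)CC/C=C(\C)CCl)[C@@H](O1)[C@@H](O)/C(C)=C/CS(=O)(=O)c2ccccc2 | intermediate
24 | (4R,5R)-4-[(2S,3S,6E)-8-chloro-7-methyl-2,3-bis(triethylsilyloxy)-3-[(triethylsilyloxy)methyl]oct-6-en-1-yl]-5-[(1S,2E)-2-methyl-4-(phenylsulfonyl)-1-(triethylsilyloxy)but-2-en-1-yl]oxolan-2-one | O=C1C[C@@H](C[C@H](O[Si](CC)(CC)CC)[C@@](O[Si](CC)(CC)CC)(CO[Si](CC)(CC)CC)CC/C=C(\C)CCl)[C@@H](O1)[C@@H](O[Si](CC)(CC)CC)/C(C)=C/CS(=O)(=O)c2ccccc2 | intermediate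
25 | (1R,2R,3S,12S,13S,4E,8E)-6-(phenylsulfonyl)-3,12,13,20-tetrakis(triethylsilyloxy)cembra-4,8-dien-16,2-olide (C6 epimers) | C1C(=O)O[C@@H]2[C@@H]1C[C@H](O[Si](CC)(CC)CC)[C@@](O[Si](CC)(CC)CC)(CO[Si](CC)(CC)CC)CC/C=C(\C)CC(S(=O)(=O)c3ccccc3)/C=C(\C)[C@@H]2O[Si](CC)(CC)CC | intermediate
26 | (1R,2R,3S,12S,13S,4E,8E)-3,12,13,20-tetrakis(triethylsilyloxy)cembra-4,8-dien-16,2-olide | C1C(=O)O[C@@H]2[C@@H]1C[C@H](O[Si](CC)(CC)CC)[C@@](O[Si](CC)(CC)CC)(CO[Si](CC)(CC)CC)CC/C=C(\C)CC/C=C(\C)[C@@H]2O[Si](CC)(CC)CC | intermediate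
27 | (1R,2R,3S,12S,13S,4E,8E)-17-(dimethylamino)-3,12,13,20-tetrakis(triethylsilyloxy)cembra-4,8-dien-16,2-olide (C15 epimers) | CN(C)CC1C(=O)O[C@@H]2[C@@H]1C[C@H](O[Si](CC)(CC)CC)[C@@](O[Si](CC)(CC)CC)(CO[Si](CC)(CC)CC)CC/C=C(\C)CC/C=C(\C)[C@@H]2O[Si](CC)(CC)CC | intermediate
28 | N,N,N-trimethylammonium iodide of 27 (17-trimethylammonio lactone iodide) | C[N+](C)(C)CC1C(=O)O[C@@H]2[C@@H]1C[C@H](O[Si](CC)(CC)CC)[C@@](O[Si](CC)(CC)CC)(CO[Si](CC)(CC)CC)CC/C=C(\C)CC/C=C(\C)[C@@H]2O[Si](CC)(CC)CC.[I-] | intermediate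
29 | (1R,2R,3S,12S,13S,4E,8E)-3,12,13,20-tetrakis(triethylsilyloxy)cembra-4,8,15(17)-trien-16,2-olide | C=C1C(=O)O[C@@H]2[C@@H]1C[C@H](O[Si](CC)(CC)CC)[C@@](O[Si](CC)(CC)CC)(CO[Si](CC)(CC)CC)CC/C=C(\C)CC/C=C(\C)[C@@H]2O[Si](CC)(CC)CC | intermediate
30 | (1R,2R,3S,12S,13S,4E,8E)-3,12,13,20-tetrahydroxycembra-4,8,15(17)-trien-16,2-olide | C=C1C(=O)O[C@@H]2[C@@H]1C[C@H](O)[C@@](O)(CO)CC/C=C(\C)CC/C=C(\C)[C@@H]2O | target

Total steps: 19. Longest linear sequence: 14 steps (steps 1 to 7, then 13 to 19).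

**Steps most likely to fail**

Step 15. The sulfonyl carbanion may expel the C3 silyloxy group by vinylogous β-elimination (giving a sulfonyl diene), or alkylate a second molecule instead of closing the ring. The fallback changes the protecting-group order so that C3 carries an alkoxide, which cannot leave, during the cyclisation. It sets out from 13 and 22 and comes back at 25. Compound 13 would be silylated on its three hydroxyls (Et3SiOTf, 2,6-lutidine) to (2S,3R)-2-[(3E)-5-chloro-4-methylpent-3-en-1-yl]-4-iodo-1,2,3-tris(triethylsilyloxy)butane F1. Radical addition of F1 to 22 under the conditions of step 13 should give the C3-hydroxy seco compound F2. Cyclisation of F2 as its alkoxide–carbanion dianion (2.2 equiv KN(SiMe3)2, THF, high dilution) should give the macrocyclic 3-hydroxy-6-(phenylsulfonyl) lactone F3, and silylation of F3 with Et3SiOTf returns to 25.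

Step 3. The ketone addition may show poor or reversed facial selectivity if a non-chelated (Felkin–Anh) transition state competes with the magnesium chelate, which would give the C12 epimer. The fallback reverses the order in which the two carbon substituents of C12 are introduced, so that the same non-chelated preference leads to the required 12S centre. It sets out from Grignard reagent 4 (made from 3) and commercial L-erythrulose, and comes back at 9. L-erythrulose would be converted (2,2-dimethoxypropane, TsOH) into its 3,4-acetonide 1-[(4S)-2,2-dimethyl-1,3-dioxolan-4-yl]-2-hydroxyethan-1-one F4, and silylated (t-BuPh2SiCl, imidazole) to the silyl ether F5. Addition of 4 at −78 °C should give the tertiary alcohol (2S)-1-[(tert-butyldiphenylsilyl)oxy]-2-[(4S)-2,2-dimethyl-1,3-dioxolan-4-yl]-6-methylhept-5-en-2-ol F6, and Bu4NF would then remove the silyl group to give 9.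

Step 16. The borohydride may attack the lactone, or hydride may be delivered to C4 with transposition of the olefin. The fallback accepts reduction of the lactone and restores it by oxidation. It sets out from 25 and comes back at 26. Treatment of 25 with LiBHEt3 and PdCl2[Ph2P(CH2)3PPh2] in THF at 0 °C, the established regioselective variant of this reduction, should remove the sulfone with hydride delivery to C6 and reduce the lactone to (1S,2R,3S,12S,13S,4E,8E)-3,12,13,20-tetrakis(triethylsilyloxy)cembra-4,8-diene-2,16-diol F7. Oxidation of F7 with TEMPO and PhI(OAc)2 (primary alcohol to aldehyde, lactol, then lactone) gives 26.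

Further compounds
F1 | step 15 | (2S,3R)-2-[(3E)-5-chloro-4-methylpent-3-en-1-yl]-4-iodo-1,2,3-tris(triethylsilyloxy)butane | CC[Si](CC)(CC)OC[C@@](O[Si](CC)(CC)CC)(CC/C=C(\C)CCl)[C@@H](O[Si](CC)(CC)CC)CI
F2 | step 15 | (4R,5R)-4-[(2S,3S,6E)-8-chloro-7-methyl-2,3-bis(triethylsilyloxy)-3-[(triethylsilyloxy)methyl]oct-6-en-1-yl]-5-[(1S,2E)-1-hydroxy-2-methyl-4-(phenylsulfonyl)but-2-en-1-yl]oxolan-2-one | O=C1C[C@@H](C[C@H](O[Si](CC)(CC)CC)[C@@](O[Si](CC)(CC)CC)(CO[Si](CC)(CC)CC)CC/C=C(\C)CCl)[C@@H](O1)[C@@H](O)/C(C)=C/CS(=O)(=O)c2ccccc2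
F3 | step 15 | (1R,2R,3S,12S,13S,4E,8E)-3-hydroxy-6-(phenylsulfonyl)-12,13,20-tris(triethylsilyloxy)cembra-4,8-dien-16,2-olide (C6 epimers) | C1C(=O)O[C@@H]2[C@@H]1C[C@H](O[Si](CC)(CC)CC)[C@@](O[Si](CC)(CC)CC)(CO[Si](CC)(CC)CC)CC/C=C(\C)CC(S(=O)(=O)c3ccccc3)/C=C(\C)[C@@H]2O
F4 | step 3 | 1-[(4S)-2,2-dimethyl-1,3-dioxolan-4-yl]-2-hydroxyethan-1-one (3,4-O-isopropylidene-L-erythrulose) | OCC(=O)[C@@H]1COC(C)(C)O1
F5 | step 3 | 2-[(tert-butyldiphenylsilyl)oxy]-1-[(4S)-2,2-dimethyl-1,3-dioxolan-4-yl]ethan-1-one | CC(C)(C)[Si](OCC(=O)[C@@H]1COC(C)(C)O1)(c1ccccc1)c1ccccc1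
F6 | step 3 | (2S)-1-[(tert-butyldiphenylsilyl)oxy]-2-[(4S)-2,2-dimethyl-1,3-dioxolan-4-yl]-6-methylhept-5-en-2-ol | CC(C)(C)[Si](OC[C@@](O)(CCC=C(C)C)[C@@H]1COC(C)(C)O1)(c1ccccc1)c1ccccc1
F7 | step 16 | (1S,2R,3S,12S,13S,4E,8E)-3,12,13,20-tetrakis(triethylsilyloxy)cembra-4,8-diene-2,16-diol | OCC[C@H]1C[C@H](O[Si](CC)(CC)CC)[C@@](O[Si](CC)(CC)CC)(CO[Si](CC)(CC)CC)CC/C=C(\C)CC/C=C(\C)[C@H](O[Si](CC)(CC)CC)[C@@H]1O
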